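**Plan**
- Retrosynthesis: the two aryl–prenyl bonds (C6 and C8 of ring A) are cut first. Ring C is then cut at C2–C3 and C4–C4a together, leaving an aryl 3,4-dimethoxybenzyl ether and a two-carbon ynamide (a ketene equivalent).
- Enabling feature: C2 lies between O1 and ring B, so in the ether its C–H is a 3,4-dimethoxybenzylic, hydridic C–H that DDQ removes. C4a of ring A is ortho to O1 and para to the C7 oxygen, hence strongly nucleophilic.
- Forward order: resorcinol is mono-silylated, O1–C2 is made by Mitsunobu etherification, and ring C is closed in one oxidative formal [4+2] annulation. Desilylation, di-iodination at C6/C8 and a double Stille prenylation follow.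
- Stereochemistry: the only stereocentre, C2 (S), is set in the annulation by the chiral counteranion of a confined Brønsted acid. All later steps are neutral or buffered so that the flavanone cannot racemize by ring opening.
- The prenyl groups come last because their alkenes would be attacked by the cationic intermediates of the annulation.

Key step: step 3

Remark: "IDPi acid" is a confined imidodiphosphorimidate Brønsted acid built from two homochiral 3,3'-bis[3,5-bis(trifluoromethyl)phenyl]-1,1'-bi-2-naphthol units with N-trifluoromethanesulfonyl groups. Its sense of induction on an O-aryl oxocarbenium ion cannot be predicted with certainty, so a calibration run settles which enantiomer of the acid gives 2S.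

**Step 1**
Reactants: 1 resorcinol (benzene-1,3-diol)
Product: 2 3-[tri(propan-2-yl)silyloxy]phenol
Conditions: 1 (3 equiv), TIPSCl (1 equiv), imidazole, DMF, 0 °C to rt
Reagents that add atoms: chlorotri(propan-2-yl)silane (TIPSCl), CC(C)[Si](Cl)(C(C)C)C(C)C
Why: Silylation of a phenol with a silyl chloride and imidazole, in which the excess of the symmetric diol should keep disilylation low and the unreacted diol is washed out with water.

**Step 2**
Reactants: 2 3-[tri(propan-2-yl)silyloxy]phenol; 3 (3,4-dimethoxyphenyl)methanol
Product: 4 {3-[(3,4-dimethoxyphenyl)methoxy]phenoxy}tri(propan-2-yl)silane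
Conditions: PPh3, DIAD, THF, 0 °C to rt
Reagents that add atoms: none
Why: Mitsunobu etherification of a phenol with a primary benzylic alcohol, run under neutral conditions that should leave the aryl silyl ether untouched.

**Step 3**
Reactants: 4 {3-[(3,4-dimethoxyphenyl)methoxy]phenoxy}tri(propan-2-yl)silane; 5 N-ethynyl-N,4-dimethylbenzenesulfonamide
Product: 8 (2S)-2-(3,4-dimethoxyphenyl)-7-[tri(propan-2-yl)silyloxy]-2,3-dihydro-4H-chromen-4-one, via DDQH acetal 6 (not isolated), via ene-sulfonamide 7 (not isolated)
Conditions: DDQ (1.0 equiv), 4 Å MS, anhydrous CH2Cl2, 0 °C; then 5 (1.5 equiv), IDPi acid (5 mol %) of the handedness that delivers (2S)-8, CH2Cl2/toluene, −78 °C; then 1 M aq. HCl, THF, 0 °C to rt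
Reagents that add atoms: water, O
Why: Proposed new method: DDQ abstracts the hydridic benzylic hydrogen of 4 to give the covalent DDQH acetal 6, the IDPi acid re-ionizes 6 by loss of the hydroquinone oxygen (the better leaving group, so only the O-aryl oxocarbenium ion forms) while DDQH2 precipitates, the terminal carbon of ynamide 5 adds to the oxocarbenium carbon (C2–C3), the keteniminium carbon so formed is attacked by C4a of ring A (C4–C4a), proton loss returns the acid and gives 7, and aqueous acid hydrolyses the ene-sulfonamide to ketone 8. The closest known reaction types are the Povarov reaction and its oxygen analogue (formal [4+2] annulation of N-aryl iminium or O-aryl oxocarbenium ions with electron-rich π partners), DDQ-mediated oxidative C–H functionalization of benzylic ethers, Friedel–Crafts closures of ynamide-derived keteniminium ions and enantioselective additions to oxocarbenium ions paired with confined chiral anions; their combination in one enantioselective operation is new. Ring C closes in a 6-exo-dig Friedel–Crafts attack on the sp carbon of the keteniminium ion, with the C3=C4 bond inside the new ring. C2 is set in the ynamide addition, in which the chiral counteranion shields one face of the planar oxocarbenium ion; no other stereocentre is formed. The step needs closure at C4a rather than at the carbon between the two ring A oxygens, at ring B (five-membered aminoindene) or at O1 (oxetene), which the ortho/para-dioxygenated C4a, the bulky TIPS group and the strain-free six-membered transition state should secure, and it needs the ion pair with the DDQH anion to stay unreactive, which the low temperature and the low-polarity solvent should secure.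

**Step 4**
Reactants: 8 (2S)-2-(3,4-dimethoxyphenyl)-7-[tri(propan-2-yl)silyloxy]-2,3-dihydro-4H-chromen-4-one
Product: 9 (2S)-2-(3,4-dimethoxyphenyl)-7-hydroxy-2,3-dihydro-4H-chromen-4-one
Conditions: TBAF (1.1 equiv), AcOH (1.5 equiv), THF, 0 °C
Reagents that add atoms: none
Why: Fluoride-mediated desilylation of an aryl silyl ether, buffered with acetic acid so that no free phenoxide or fluoride base can open the flavanone to the chalcone, which is the racemization pathway.

**Step 5**
Reactants: 9 (2S)-2-(3,4-dimethoxyphenyl)-7-hydroxy-2,3-dihydro-4H-chromen-4-one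
Product: 10 (2S)-2-(3,4-dimethoxyphenyl)-7-hydroxy-6,8-diiodo-2,3-dihydro-4H-chromen-4-one
Conditions: NIS (2.1 equiv), DMF, 0 °C to rt, dark
Reagents that add atoms: N-iodosuccinimide (NIS), O=C1CCC(=O)N1I
Why: Electrophilic aromatic iodination, in which C6 and C8 are each ortho to the free C7 hydroxyl, ortho or para to O1 and meta to the carbonyl, so that both should react well before the ether-only ring B under acid-free conditions.

**Step 6**
Reactants: 10 (2S)-2-(3,4-dimethoxyphenyl)-7-hydroxy-6,8-diiodo-2,3-dihydro-4H-chromen-4-one; 11 tributyl(3-methylbut-2-en-1-yl)stannane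
Product: 12 (2S)-2-(3,4-dimethoxyphenyl)-7-hydroxy-6,8-bis(3-methylbut-2-en-1-yl)-2,3-dihydro-4H-chromen-4-one (IN0946)
Conditions: 11 (4 equiv), Pd(PPh3)4 (10 mol %), DMF, 80 °C
Reagents that add atoms: none
Why: Double Stille coupling, in which each aryl iodide adds oxidatively to zerovalent palladium, the allylic stannane transmetalates and reductive elimination at the unsubstituted allyl terminus should give the linear 3-methylbut-2-enyl groups under neutral conditions that leave C2 untouched.

**Compound list**
1 | resorcinol (benzene-1,3-diol) | Oc1cccc(O)c1 | starting material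
2 | 3-[tri(propan-2-yl)silyloxy]phenol | CC(C)[Si](Oc1cccc(O)c1)(C(C)C)C(C)C | intermediate
3 | (3,4-dimethoxyphenyl)methanol | COc1ccc(CO)cc1OC | starting material
4 | {3-[(3,4-dimethoxyphenyl)methoxy]phenoxy}tri(propan-2-yl)silane | COc1ccc(COc2cccc(O[Si](C(C)C)(C(C)C)C(C)C)c2)cc1OC | intermediate
5 | N-ethynyl-N,4-dimethylbenzenesulfonamide | C#CN(C)S(=O)(=O)c1ccc(C)cc1 | starting material
6 | 4,5-dichloro-3-hydroxy-6-[(3,4-dimethoxyphenyl){3-[tri(propan-2-yl)silyloxy]phenoxy}methoxy]benzene-1,2-dicarbonitrile (racemic DDQH acetal) | COc1ccc(C(Oc2cccc(O[Si](C(C)C)(C(C)C)C(C)C)c2)Oc2c(Cl)c(Cl)c(O)c(C#N)c2C#N)cc1OC | intermediate (not isolated)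
7 | N-[(2S)-2-(3,4-dimethoxyphenyl)-7-[tri(propan-2-yl)silyloxy]-2H-chromen-4-yl]-N,4-dimethylbenzenesulfonamide | COc1ccc([C@@H]2C=C(N(C)S(=O)(=O)c3ccc(C)cc3)c3ccc(O[Si](C(C)C)(C(C)C)C(C)C)cc3O2)cc1OC | intermediate (not isolated)
8 | (2S)-2-(3,4-dimethoxyphenyl)-7-[tri(propan-2-yl)silyloxy]-2,3-dihydro-4H-chromen-4-one | COc1ccc([C@@H]2CC(=O)c3ccc(O[Si](C(C)C)(C(C)C)C(C)C)cc3O2)cc1OC | intermediate
9 | (2S)-2-(3,4-dimethoxyphenyl)-7-hydroxy-2,3-dihydro-4H-chromen-4-one | COc1ccc([C@@H]2CC(=O)c3ccc(O)cc3O2)cc1OC | intermediate
10 | (2S)-2-(3,4-dimethoxyphenyl)-7-hydroxy-6,8-diiodo-2,3-dihydro-4H-chromen-4-one | COc1ccc([C@@H]2CC(=O)c3cc(I)c(O)c(I)c3O2)cc1OC | intermediate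
11 | tributyl(3-methylbut-2-en-1-yl)stannane | CCCC[Sn](CCCC)(CCCC)CC=C(C)C | starting material
12 | (2S)-2-(3,4-dimethoxyphenyl)-7-hydroxy-6,8-bis(3-methylbut-2-en-1-yl)-2,3-dihydro-4H-chromen-4-one (IN0946) | COc1ccc([C@@H]2CC(=O)c3cc(CC=C(C)C)c(O)c(CC=C(C)C)c3O2)cc1OC | target

**Count**
Total steps: 6. Longest linear sequence: 6 steps (1 → 2 → 4 → 8 → 9 → 10 → 12).

**Steps most likely to fail**

1. Step 3 (proposed new method). Several processes could defeat it:
   - The ion pair with the DDQH anion may react without the chiral acid, giving poor facial selectivity.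
   - The oxocarbenium ion may alkylate ring A of a second molecule.
   - The ynamide may be consumed by the acid or by the hydroquinone.
   - The keteniminium ion may close onto ring B or onto O1.

   Fallback with known chemistry, setting out from resorcinol 1 and coming back at 8. Nencki acylation of 1 (AcOH, ZnCl2, 140 °C) should give 1-(2,4-dihydroxyphenyl)ethan-1-one F1. Ring closure with triethyl orthoformate and HClO4, followed by hot water, should give 7-hydroxy-4H-chromen-4-one F2. Silylation (TIPSCl, imidazole, DMF) should give 7-[tri(propan-2-yl)silyloxy]-4H-chromen-4-one F3. Asymmetric conjugate addition of (3,4-dimethoxyphenyl)boronic acid to F3 then sets C2 and should deliver 8. It is catalysed by divalent palladium, Pd(OCOCF3)2, with a chiral 2-(4-tert-butyl-4,5-dihydrooxazol-2-yl)pyridine ligand (NH4PF6, water, ClCH2CH2Cl, 60 °C). The ligand antipode is chosen for 2S.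

2. Step 6. The allyl group may be delivered through its substituted terminus (reverse-prenyl isomers). The acidic di-iodophenol may protonate the stannane, and protodeiodination may compete with the second coupling.

   Fallback setting out from 10 and coming back at 12. Double Stille coupling with allyltributylstannane (Pd(PPh3)4, DMF, 80 °C) has no regiochemical ambiguity and should give (2S)-2-(3,4-dimethoxyphenyl)-7-hydroxy-6,8-di(prop-2-en-1-yl)-2,3-dihydro-4H-chromen-4-one F4. Cross-metathesis of both allyl groups with excess 2-methylbut-2-ene (second-generation Grubbs catalyst, CH2Cl2, 40 °C) should then give 12.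

3. Step 5. Iodination of ring B may compete, or the second iodination may stall once the phenol has become less electron-rich.

   Fallback without halogenation, setting out from 9 and coming back at 12. O-Alkylation with 1-bromo-3-methylbut-2-ene (K2CO3, acetone, rt) should give (2S)-2-(3,4-dimethoxyphenyl)-7-[(3-methylbut-2-en-1-yl)oxy]-2,3-dihydro-4H-chromen-4-one F5. A [1,3]-shift of the prenyl group on acidic montmorillonite K10 clay (CH2Cl2, 0 °C), drawn for migration to C8 between the two ring oxygens, should give (2S)-2-(3,4-dimethoxyphenyl)-7-hydroxy-8-(3-methylbut-2-en-1-yl)-2,3-dihydro-4H-chromen-4-one F6. A second O-alkylation under the same conditions should give (2S)-2-(3,4-dimethoxyphenyl)-8-(3-methylbut-2-en-1-yl)-7-[(3-methylbut-2-en-1-yl)oxy]-2,3-dihydro-4H-chromen-4-one F7. A second clay-promoted shift into the remaining ortho position C6 should then give 12.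

**Further compounds**
F1 | step 3 | 1-(2,4-dihydroxyphenyl)ethan-1-one | CC(=O)c1ccc(O)cc1O
F2 | step 3 | 7-hydroxy-4H-chromen-4-one | O=c1ccoc2cc(O)ccc12
F3 | step 3 | 7-[tri(propan-2-yl)silyloxy]-4H-chromen-4-one | CC(C)[Si](Oc1ccc2c(=O)ccoc2c1)(C(C)C)C(C)C
F4 | step 6 | (2S)-2-(3,4-dimethoxyphenyl)-7-hydroxy-6,8-di(prop-2-en-1-yl)-2,3-dihydro-4H-chromen-4-one | COc1ccc([C@@H]2CC(=O)c3cc(CC=C)c(O)c(CC=C)c3O2)cc1OC
F5 | step 5 | (2S)-2-(3,4-dimethoxyphenyl)-7-[(3-methylbut-2-en-1-yl)oxy]-2,3-dihydro-4H-chromen-4-one | COc1ccc([C@@H]2CC(=O)c3ccc(OCC=C(C)C)cc3O2)cc1OC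
F6 | step 5 | (2S)-2-(3,4-dimethoxyphenyl)-7-hydroxy-8-(3-methylbut-2-en-1-yl)-2,3-dihydro-4H-chromen-4-one | COc1ccc([C@@H]2CC(=O)c3ccc(O)c(CC=C(C)C)c3O2)cc1OC
F7 | step 5 | (2S)-2-(3,4-dimethoxyphenyl)-8-(3-methylbut-2-en-1-yl)-7-[(3-methylbut-2-en-1-yl)oxy]-2,3-dihydro-4H-chromen-4-one | COc1ccc([C@@H]2CC(=O)c3ccc(OCC=C(C)C)c(CC=C(C)C)c3O2)cc1OC
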